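**Plan**
- Retrosynthesis: the hydroxyquinone goes back to a 4‑chlororesorcinol (oxidation at its one free ring CH) and then to a 3‑alkylorsellinate ester; the six‑membered ring is cut at quinone C1–C2 and C4–C5 (C1=O, C2–Cl, C3–Me, C4=O, C5–OH, C6–side chain).
- Enabling feature: in the quinone ring the side‑chain carbon C6 lies between two oxygen‑bearing carbons (C5–OH, C1=O), a latent 2‑alkylmalonyl unit; the C2–C3(Me)–C4 triad is the γ,β,α‑carbon set of 3‑methylbut‑2‑enoate. A [3+3] union closes the ring; the ester on C4 is a temporary activator, later exchanged for the quinone oxygen, and Cl is put on C2 afterwards.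
- Side chain: malonate joined at C2''=C3'' by cross‑metathesis, C4''–OH by enone reduction, C1'–C5'' by Mukaiyama–Michael addition to a 4‑methylcyclohexenone.
- Forward order: cyclohexanone ring (Michael/aldol, then two conjugate additions) → chain and malonic acid → benzene ring by the [3+3] step → chlorination, decarboxylation, oxidation to the quinone, deprotection.
- Stereochemistry: C6' from the organocatalytic Michael addition; C1' (cuprate anti to the C6' methyl) and C2' (enolate methylation anti to the axial acetate arm) by substrate control; C4'' by CBS reduction; E alkene from conjugation in the metathesis.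

Key step: step 12

Locants: primes = cyclohexanone ring (C1' quaternary, C2' = CHMe next to C3'=O, C6' = other CHMe); double primes = pentenyl chain (C1'' on the quinone).
Shorthand: Sp = (6R,7S,8S)-6,7,8-trimethyl-1,4-dioxaspiro[4.5]decan-7-yl; SC = (2E,4S)-4-{[tert-butyl(dimethyl)silyl]oxy}-3-methyl-5-Sp-pent-2-en-1-yl.
Assumption: C2' (α to the ring ketone) is taken to be less stable than its epimer, so it is set kinetically and the ketone is kept as a dioxolane from step 5 to step 16.

Step 1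
Reactants: 1 propanal; 2 but-3-en-2-one
Product: 4 (4S)-4-methylcyclohex-2-en-1-one, via (2S)-2-methyl-5-oxohexanal 3 (not isolated)
Conditions: (R)-2-[methoxy(diphenyl)methyl]pyrrolidine (5 mol %), ethyl 3,4-dihydroxybenzoate (20 mol %), neat, 4 °C; then LiOH (10 mol %), iPrOH, 23 °C
Reagents that add atoms: none
Why: Enamine-catalysed Michael addition in which the diphenyl(methoxy)methyl group of the R catalyst should shield one face of the propanal enamine and set the methyl-bearing centre (future C6') as S, followed by intramolecular aldol condensation (Robinson-type annulation).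

Step 2
Reactants: 4 (4S)-4-methylcyclohex-2-en-1-one; 5 tert-butyl[(1-methoxyethenyl)oxy]dimethylsilane
Product: 6 methyl 2-[(1R,6S)-3-{[tert-butyl(dimethyl)silyl]oxy}-6-methylcyclohex-2-en-1-yl]acetate
Conditions: TBSOTf (5 mol %), CH2Cl2, −78 °C
Reagents that add atoms: none
Why: Mukaiyama–Michael addition with silyl transfer gives the regiodefined silyl enol ether; the ketene acetal should enter anti to the ring methyl, but this new centre is erased in step 3.

Step 3
Reactants: 6 methyl 2-[(1R,6S)-3-{[tert-butyl(dimethyl)silyl]oxy}-6-methylcyclohex-2-en-1-yl]acetate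
Product: 7 methyl 2-[(6S)-6-methyl-3-oxocyclohex-1-en-1-yl]acetate
Conditions: Pd(OAc)2 (1.05 equiv), MeCN, 23–40 °C
Reagents that add atoms: none
Why: Saegusa–Ito oxidation, in which the oxa-π-allylpalladium species loses the β-hydrogen of the ring CH carrying the acetate arm, restores the enone now substituted at its β-carbon and leaves C6' untouched.

Step 4
Reactants: 7 methyl 2-[(6S)-6-methyl-3-oxocyclohex-1-en-1-yl]acetate
Product: 9 methyl 2-[(1S,2R,6S)-1,2,6-trimethyl-3-oxocyclohexyl]acetate, via lithium enolate 8 (not isolated)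
Conditions: Me2CuLi (from CuBr·SMe2 and 2 MeLi), Et2O, −40 → 0 °C; then MeI, DMPU, THF, −20 → 23 °C
Reagents that add atoms: lithium dimethylcuprate, [Li+].C[Cu-]C; iodomethane, CI
Why: Cuprate conjugate addition to the β,β-disubstituted enone should occur anti to the adjacent C6' methyl (quaternary C1'), and the regiodefined enolate should then be methylated anti to the axial CH2CO2Me arm in the half-chair that keeps the C6' methyl equatorial, placing the C2' methyl cis to the quaternary methyl (enolate alkylation under kinetic control).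

Step 5
Reactants: 9 methyl 2-[(1S,2R,6S)-1,2,6-trimethyl-3-oxocyclohexyl]acetate
Product: 10 methyl 2-Sp-acetate
Conditions: (TMSOCH2)2, TMSOTf (5 mol %), CH2Cl2, −78 → −20 °C; pyridine quench
Reagents that add atoms: 1,2-bis(trimethylsilyloxy)ethane, C[Si](C)(C)OCCO[Si](C)(C)C
Why: Silyl-triflate-catalysed ketalisation at low temperature should not enolise the ketone, so C2' is carried over unchanged and is then protected from base.

Step 6
Reactants: 10 methyl 2-Sp-acetate
Product: 12 3-methyl-1-Sp-but-3-en-2-one, via Weinreb amide 11 (not isolated)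
Conditions: MeNHOMe·HCl, iPrMgCl, THF, −20 °C; then CH2=C(Me)MgBr, −20 → 0 °C; cold aq. NH4Cl
Reagents that add atoms: isopropenylmagnesium bromide, CC(=C)[Mg]Br
Why: One-pot Weinreb ketone synthesis: the magnesium amide turns the ester into the N-methoxy-N-methylamide, whose chelated adduct with the vinyl Grignard reagent releases the enone only on work-up.

Step 7
Reactants: 12 3-methyl-1-Sp-but-3-en-2-one; 13 dimethyl 2-(prop-2-en-1-yl)propanedioate
Product: 14 dimethyl 2-[(2E)-3-methyl-4-oxo-5-Sp-pent-2-en-1-yl]propanedioate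
Conditions: 13 (3 equiv), second-generation Hoveyda–Grubbs catalyst (5 mol %), CH2Cl2, 40 °C
Reagents that add atoms: none
Why: Olefin cross-metathesis of a 1,1-disubstituted enone with excess terminal alkene; conjugation with the ketone should make the E trisubstituted alkene the product.

Step 8
Reactants: 14 dimethyl 2-[(2E)-3-methyl-4-oxo-5-Sp-pent-2-en-1-yl]propanedioate
Product: 15 dimethyl 2-[(2E,4S)-4-hydroxy-3-methyl-5-Sp-pent-2-en-1-yl]propanedioate
Conditions: (R)-2-methyl-CBS-oxazaborolidine (20 mol %), catecholborane, toluene, −78 °C; then MeOH, aq. NaHCO3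
Reagents that add atoms: none
Why: Corey–Bakshi–Shibata reduction in which the alkenyl group acts as the large substituent, so the R catalyst is expected to deliver hydride to the face giving the 4''S allylic alcohol, with 1,2-selectivity over the alkene and esters.

Step 9
Reactants: 15 dimethyl 2-[(2E,4S)-4-hydroxy-3-methyl-5-Sp-pent-2-en-1-yl]propanedioate
Product: 16 dimethyl 2-SC-propanedioate
Conditions: TBSOTf, 2,6-lutidine, CH2Cl2, −78 °C
Reagents that add atoms: tert-butyldimethylsilyl triflate, CC(C)(C)[Si](C)(C)OS(=O)(=O)C(F)(F)F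
Why: Silylation of the hindered secondary allylic alcohol under weakly basic conditions keeps it out of the acid chloride chemistry that follows.

Step 10
Reactants: 16 dimethyl 2-SC-propanedioate
Product: 17 2-SC-propanedioic acid
Conditions: LiOH, THF/MeOH/H2O, 23 °C; then 1 M HCl to pH 3, 0 °C
Reagents that add atoms: lithium hydroxide, [Li+].[OH-]
Why: Saponification of the malonic diester at room temperature, below the temperature at which a monoalkylmalonic acid decarboxylates; silyl ether and dioxolane are base-stable.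

Step 11
Reactants: 18 ethyl 3-methylbut-2-enoate
Product: 19 [(1-ethoxy-3-methylbuta-1,3-dien-1-yl)oxy]trimethylsilane
Conditions: LDA, THF, −78 °C; TMSCl, −78 → 23 °C
Reagents that add atoms: chlorotrimethylsilane, C[Si](C)(C)Cl
Why: γ-Deprotonation of the enoate (either methyl group gives the same dienolate) and O-silylation give the vinylogous silyl ketene acetal.

Step 12
Reactants: 17 2-SC-propanedioic acid; 19 [(1-ethoxy-3-methylbuta-1,3-dien-1-yl)oxy]trimethylsilane
Product: 24 ethyl 2,4-dihydroxy-6-methyl-3-SC-benzoate, via malonyl dichloride 20 (not isolated), via chlorocarbonyl ketene 21 (not isolated), via acylketene 22 (not isolated), via cyclohexadienone 23 (not isolated)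
Conditions: 1-chloro-N,N,2-trimethylprop-1-en-1-amine (2.1 equiv), CH2Cl2, 0 → 23 °C; Et3N (1.05 equiv), −78 °C; 19 (1.1 equiv) added slowly, −78 → 40 °C; aq. NH4Cl
Reagents that add atoms: none
Why: Proposed new method: triethylamine converts malonyl dichloride 20 into (chlorocarbonyl)ketene 21, whose ketene carbon is attacked by the unhindered terminal CH2 (γ-carbon) of 19 with loss of Me3SiCl to give acylketene 22 (first new ring bond, future quinone C1–C2); enolisation of the new ketone toward the doubly activated CH2 gives a dienylketene that closes onto the ester-bearing α-carbon (second new ring bond, future quinone C4–C5), and cyclohexadienone 23 tautomerises to the aromatic resorcylate. The closest known reaction types are the C-acylation of silyl ketene acetals by acid chlorides through ketenes with a tertiary amine, the formal [3+3] cyclocondensation of silyl dienol ethers with 1,3-dielectrophiles, cyclocondensations of (chlorocarbonyl)ketenes with 1,3-dinucleophiles and the dienylketene ring closure that ends the Danheiser benzannulation; new is their union on a vinylogous silyl ketene acetal, so that a 2-alkylmalonyl unit and a C4 ester give a pentasubstituted benzene. The ring closes in the six-membered carbocyclic mode by thermal 6π electrocyclisation, equivalent to C-acylation of the dienol terminus by the ketene. The only new sp3 centre, the ring CH of 23, is erased on aromatisation, so no stereocentre is formed and the existing ones are remote from the reacting atoms. The step needs γ- over α-attack of 19 (vinylogous reactivity, the α-carbon being the more hindered), C- over O-closure (after γ-acylation an oxygen could only close a four- or eight-membered ring) and mono- over bis-acylation (slow addition of 19 to 21 at 1:1 stoichiometry, the ring closure being intramolecular).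

Step 13
Reactants: 24 ethyl 2,4-dihydroxy-6-methyl-3-SC-benzoate
Product: 25 ethyl 5-chloro-2,4-dihydroxy-6-methyl-3-SC-benzoate
Conditions: NCS (1.05 equiv), iPr2NH (10 mol %), CH2Cl2, 0 °C
Reagents that add atoms: N-chlorosuccinimide, O=C1CCC(=O)N1Cl
Why: Electrophilic aromatic chlorination at the single free ring position (ortho to one hydroxyl, para to the other), with an N-chloroamine as the ortho-directing carrier that should leave the trisubstituted alkene alone.

Step 14
Reactants: 25 ethyl 5-chloro-2,4-dihydroxy-6-methyl-3-SC-benzoate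
Product: 27 4-chloro-5-methyl-2-SC-benzene-1,3-diol, via carboxylic acid 26 (not isolated)
Conditions: NaOH (2 M aq.), MeOH, reflux, Ar; then 1 M HCl to pH 6, 0 °C
Reagents that add atoms: none
Why: Decarboxylative saponification of a 2,4-dihydroxybenzoate (ipso-protonation para to a hydroxyl, loss of CO2) removes the activating ester; the dioxolane shields C2' from the base.

Step 15
Reactants: 27 4-chloro-5-methyl-2-SC-benzene-1,3-diol
Product: 28 2-chloro-5-hydroxy-3-methyl-6-SC-cyclohexa-2,5-diene-1,4-dione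
Conditions: (KSO3)2NO (2.5 equiv), KH2PO4 buffer, acetone/H2O, 0 → 23 °C
Reagents that add atoms: potassium nitrosodisulfonate, [K+].[K+].[O]N(S(=O)(=O)[O-])S(=O)(=O)[O-]
Why: Teuber oxidation of the resorcinol at its only free ring CH (para to one hydroxyl) gives the 2-hydroxy-1,4-benzoquinone, so the carbon that carried the ester now carries the quinone oxygen.

Step 16
Reactants: 28 2-chloro-5-hydroxy-3-methyl-6-SC-cyclohexa-2,5-diene-1,4-dione
Product: 29 2-chloro-5-hydroxy-6-{(2E,4S)-4-hydroxy-3-methyl-5-[(1S,2R,6S)-1,2,6-trimethyl-3-oxocyclohexyl]pent-2-en-1-yl}-3-methylcyclohexa-2,5-diene-1,4-dione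
Conditions: HF (48 % aq.), MeCN, 0 → 23 °C
Reagents that add atoms: water, O
Why: Fluoride cleaves the silyl ether and the weakly acidic aqueous medium hydrolyses the dioxolane much faster than it would enolise the liberated ketone, so C2' and the allylic alcohol should survive.

**Compound list**
1 | propanal | CCC=O | starting material
2 | but-3-en-2-one | CC(=O)C=C | starting material
3 | (2S)-2-methyl-5-oxohexanal | CC(=O)CC[C@H](C)C=O | intermediate
4 | (4S)-4-methylcyclohex-2-en-1-one | O=C1C=C[C@@H](C)CC1 | intermediate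
5 | tert-butyl[(1-methoxyethenyl)oxy]dimethylsilane | COC(=C)O[Si](C)(C)C(C)(C)C | starting material
6 | methyl 2-[(1R,6S)-3-{[tert-butyl(dimethyl)silyl]oxy}-6-methylcyclohex-2-en-1-yl]acetate | COC(=O)C[C@H]1C=C(O[Si](C)(C)C(C)(C)C)CC[C@@H]1C | intermediate
7 | methyl 2-[(6S)-6-methyl-3-oxocyclohex-1-en-1-yl]acetate | COC(=O)CC1=CC(=O)CC[C@@H]1C | intermediate
8 | lithium (3S,4S)-3-(2-methoxy-2-oxoethyl)-3,4-dimethylcyclohex-1-en-1-olate | [Li+].COC(=O)C[C@]1(C)C=C([O-])CC[C@@H]1C | intermediate
9 | methyl 2-[(1S,2R,6S)-1,2,6-trimethyl-3-oxocyclohexyl]acetate | COC(=O)C[C@@]1(C)[C@@H](C)CCC(=O)[C@@H]1C | intermediate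
10 | methyl 2-[(6R,7S,8S)-6,7,8-trimethyl-1,4-dioxaspiro[4.5]decan-7-yl]acetate | COC(=O)C[C@@]1(C)[C@@H](C)CCC2(OCCO2)[C@@H]1C | intermediate
11 | N-methoxy-N-methyl-2-[(6R,7S,8S)-6,7,8-trimethyl-1,4-dioxaspiro[4.5]decan-7-yl]acetamide | CON(C)C(=O)C[C@@]1(C)[C@@H](C)CCC2(OCCO2)[C@@H]1C | intermediate
12 | 3-methyl-1-[(6R,7S,8S)-6,7,8-trimethyl-1,4-dioxaspiro[4.5]decan-7-yl]but-3-en-2-one | CC(=C)C(=O)C[C@@]1(C)[C@@H](C)CCC2(OCCO2)[C@@H]1C | intermediate
13 | dimethyl 2-(prop-2-en-1-yl)propanedioate | COC(=O)C(CC=C)C(=O)OC | starting material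
14 | dimethyl 2-[(2E)-3-methyl-4-oxo-5-Sp-pent-2-en-1-yl]propanedioate | COC(=O)C(C/C=C(\C)C(=O)C[C@@]1(C)[C@@H](C)CCC2(OCCO2)[C@@H]1C)C(=O)OC | intermediate
15 | dimethyl 2-[(2E,4S)-4-hydroxy-3-methyl-5-Sp-pent-2-en-1-yl]propanedioate | COC(=O)C(C/C=C(\C)[C@@H](O)C[C@@]1(C)[C@@H](C)CCC2(OCCO2)[C@@H]1C)C(=O)OC | intermediate
16 | dimethyl 2-SC-propanedioate | COC(=O)C(C/C=C(\C)[C@@H](O[Si](C)(C)C(C)(C)C)C[C@@]1(C)[C@@H](C)CCC2(OCCO2)[C@@H]1C)C(=O)OC | intermediate
17 | 2-SC-propanedioic acid | OC(=O)C(C/C=C(\C)[C@@H](O[Si](C)(C)C(C)(C)C)C[C@@]1(C)[C@@H](C)CCC2(OCCO2)[C@@H]1C)C(=O)O | intermediate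
18 | ethyl 3-methylbut-2-enoate | CCOC(=O)C=C(C)C | starting material
19 | [(1-ethoxy-3-methylbuta-1,3-dien-1-yl)oxy]trimethylsilane (ketene acetal geometry not fixed) | CCOC(O[Si](C)(C)C)=CC(C)=C | intermediate
20 | 2-SC-propanedioyl dichloride | ClC(=O)C(C/C=C(\C)[C@@H](O[Si](C)(C)C(C)(C)C)C[C@@]1(C)[C@@H](C)CCC2(OCCO2)[C@@H]1C)C(Cl)=O | intermediate
21 | 3-oxo-2-SC-prop-2-enoyl chloride, the (chlorocarbonyl)ketene | O=C=C(C/C=C(\C)[C@@H](O[Si](C)(C)C(C)(C)C)C[C@@]1(C)[C@@H](C)CCC2(OCCO2)[C@@H]1C)C(Cl)=O | intermediate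
22 | ethyl 3-methyl-5,7-dioxo-6-SC-hepta-2,6-dienoate, the acylketene (C2=C3 geometry not fixed) | CCOC(=O)C=C(C)CC(=O)C(=C=O)C/C=C(\C)[C@@H](O[Si](C)(C)C(C)(C)C)C[C@@]1(C)[C@@H](C)CCC2(OCCO2)[C@@H]1C | intermediate
23 | ethyl 4-hydroxy-2-methyl-6-oxo-5-SC-cyclohexa-2,4-diene-1-carboxylate (both C1 epimers) | CCOC(=O)C1C(C)=CC(O)=C(C/C=C(\C)[C@@H](O[Si](C)(C)C(C)(C)C)C[C@@]2(C)[C@@H](C)CCC3(OCCO3)[C@@H]2C)C1=O | intermediate
24 | ethyl 2,4-dihydroxy-6-methyl-3-SC-benzoate | CCOC(=O)c1c(C)cc(O)c(C/C=C(\C)[C@@H](O[Si](C)(C)C(C)(C)C)C[C@@]2(C)[C@@H](C)CCC3(OCCO3)[C@@H]2C)c1O | intermediate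
25 | ethyl 5-chloro-2,4-dihydroxy-6-methyl-3-SC-benzoate | CCOC(=O)c1c(C)c(Cl)c(O)c(C/C=C(\C)[C@@H](O[Si](C)(C)C(C)(C)C)C[C@@]2(C)[C@@H](C)CCC3(OCCO3)[C@@H]2C)c1O | intermediate
26 | 5-chloro-2,4-dihydroxy-6-methyl-3-SC-benzoic acid | OC(=O)c1c(C)c(Cl)c(O)c(C/C=C(\C)[C@@H](O[Si](C)(C)C(C)(C)C)C[C@@]2(C)[C@@H](C)CCC3(OCCO3)[C@@H]2C)c1O | intermediate
27 | 4-chloro-5-methyl-2-SC-benzene-1,3-diol | Cc1cc(O)c(C/C=C(\C)[C@@H](O[Si](C)(C)C(C)(C)C)C[C@@]2(C)[C@@H](C)CCC3(OCCO3)[C@@H]2C)c(O)c1Cl | intermediate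
28 | 2-chloro-5-hydroxy-3-methyl-6-SC-cyclohexa-2,5-diene-1,4-dione | CC1=C(Cl)C(=O)C(C/C=C(\C)[C@@H](O[Si](C)(C)C(C)(C)C)C[C@@]2(C)[C@@H](C)CCC3(OCCO3)[C@@H]2C)=C(O)C1=O | intermediate
29 | 2-chloro-5-hydroxy-6-{(2E,4S)-4-hydroxy-3-methyl-5-[(1S,2R,6S)-1,2,6-trimethyl-3-oxocyclohexyl]pent-2-en-1-yl}-3-methylcyclohexa-2,5-diene-1,4-dione | CC1=C(Cl)C(=O)C(C/C=C(\C)[C@@H](O)C[C@@]2(C)[C@@H](C)CCC(=O)[C@@H]2C)=C(O)C1=O | target

Total step count: 16. Longest linear sequence: 15 (steps 1–10 and 12–16; step 11 prepares the four-carbon partner).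

**Steps most likely to fail**

Step 12 (proposed new method). The acylketene formed after the first C–C bond may be intercepted by a second molecule of the silyl dienolate or by itself before it can close the ring. Attack through the α-carbon of the dienolate, followed by closure through the ester oxygen to a pyranone, is the other failure path. The fallback uses known chemistry; it sets out from 12 and returns at 24. Cross-metathesis of 12 with (Z)-but-2-ene-1,4-diyl diacetate should give (2E)-3-methyl-4-oxo-5-Sp-pent-2-en-1-yl acetate F1. CBS reduction as in step 8 gives (2E,4S)-4-hydroxy-3-methyl-5-Sp-pent-2-en-1-yl acetate F2, and silylation as in step 9 gives the allylic acetate SC–OAc F3. Ethyl 6-methyl-2,4-dioxocyclohexane-1-carboxylate F4 (Michael–Claisen condensation of ethyl acetoacetate with ethyl but-2-enoate, NaOEt) is then allylated by F3 at the carbon between its two ring carbonyls (Tsuji–Trost reaction, Pd(PPh3)4, Et3N, THF) to give ethyl 6-methyl-2,4-dioxo-3-SC-cyclohexane-1-carboxylate F5. Dehydrogenation of F5 (DDQ, 1,4-dioxane, 60 °C) gives 24.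

Step 4. The cuprate may deprotonate the CH2 that is both α to the ester and γ to the enone instead of adding, and the hindered enolate may exchange protons before it is methylated. The fallback replaces the acetate arm by an allyl arm; it sets out from 4 and returns at 12. Copper-catalysed conjugate allylation of 4 (allylmagnesium bromide, CuBr·SMe2, TMSCl, THF, −78 °C) gives trimethyl{[(3R,4S)-4-methyl-3-(prop-2-en-1-yl)cyclohex-1-en-1-yl]oxy}silane F6. Saegusa–Ito oxidation gives (4S)-4-methyl-3-(prop-2-en-1-yl)cyclohex-2-en-1-one F7. Me2CuLi then MeI, as in step 4, gives (2R,3S,4S)-2,3,4-trimethyl-3-(prop-2-en-1-yl)cyclohexan-1-one F8. Ketalisation as in step 5 gives (6R,7S,8S)-6,7,8-trimethyl-7-(prop-2-en-1-yl)-1,4-dioxaspiro[4.5]decane F9. Ozonolysis (O3, then PPh3) gives 2-Sp-acetaldehyde F10, isopropenylmagnesium bromide gives 3-methyl-1-Sp-but-3-en-2-ol F11 (both carbinol epimers), and Dess–Martin oxidation gives 12.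

Step 13. Electrophilic chlorine may attack the trisubstituted alkene of the side chain, or add ipso at the alkylated ring carbon with loss of aromaticity. The fallback brings the chlorine in with the four-carbon partner; it sets out from 17 and returns at 25. Ethyl 4-bromo-3-methylbut-2-enoate and LiCl (acetone) give ethyl 4-chloro-3-methylbut-2-enoate F12. LDA then TMSCl, with deprotonation expected at the more acidic CH2Cl group, give [(4-chloro-1-ethoxy-3-methylbuta-1,3-dien-1-yl)oxy]trimethylsilane F13. Under the conditions of step 12, 17 and F13 should pass through 20, 21, ethyl 4-chloro-3-methyl-5,7-dioxo-6-SC-hepta-2,6-dienoate F14 and ethyl 3-chloro-4-hydroxy-2-methyl-6-oxo-5-SC-cyclohexa-2,4-diene-1-carboxylate F15 (neither isolated) to 25.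

Further compounds
F1 | step 12 | (2E)-3-methyl-4-oxo-5-Sp-pent-2-en-1-yl acetate | CC(=O)OC/C=C(\C)C(=O)C[C@@]1(C)[C@@H](C)CCC2(OCCO2)[C@@H]1C
F2 | step 12 | (2E,4S)-4-hydroxy-3-methyl-5-Sp-pent-2-en-1-yl acetate | CC(=O)OC/C=C(\C)[C@@H](O)C[C@@]1(C)[C@@H](C)CCC2(OCCO2)[C@@H]1C
F3 | step 12 | (2E,4S)-4-{[tert-butyl(dimethyl)silyl]oxy}-3-methyl-5-Sp-pent-2-en-1-yl acetate | CC(=O)OC/C=C(\C)[C@@H](O[Si](C)(C)C(C)(C)C)C[C@@]1(C)[C@@H](C)CCC2(OCCO2)[C@@H]1C
F4 | step 12 | ethyl 6-methyl-2,4-dioxocyclohexane-1-carboxylate | CCOC(=O)C1C(C)CC(=O)CC1=O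
F5 | step 12 | ethyl 6-methyl-2,4-dioxo-3-SC-cyclohexane-1-carboxylate | CCOC(=O)C1C(C)CC(=O)C(C/C=C(\C)[C@@H](O[Si](C)(C)C(C)(C)C)C[C@@]2(C)[C@@H](C)CCC3(OCCO3)[C@@H]2C)C1=O
F6 | step 4 | trimethyl{[(3R,4S)-4-methyl-3-(prop-2-en-1-yl)cyclohex-1-en-1-yl]oxy}silane | C=CC[C@H]1C=C(O[Si](C)(C)C)CC[C@@H]1C
F7 | step 4 | (4S)-4-methyl-3-(prop-2-en-1-yl)cyclohex-2-en-1-one | C=CCC1=CC(=O)CC[C@@H]1C
F8 | step 4 | (2R,3S,4S)-2,3,4-trimethyl-3-(prop-2-en-1-yl)cyclohexan-1-one | C=CC[C@@]1(C)[C@@H](C)CCC(=O)[C@@H]1C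
F9 | step 4 | (6R,7S,8S)-6,7,8-trimethyl-7-(prop-2-en-1-yl)-1,4-dioxaspiro[4.5]decane | C=CC[C@@]1(C)[C@@H](C)CCC2(OCCO2)[C@@H]1C
F10 | step 4 | 2-[(6R,7S,8S)-6,7,8-trimethyl-1,4-dioxaspiro[4.5]decan-7-yl]acetaldehyde | O=CC[C@@]1(C)[C@@H](C)CCC2(OCCO2)[C@@H]1C
F11 | step 4 | 3-methyl-1-[(6R,7S,8S)-6,7,8-trimethyl-1,4-dioxaspiro[4.5]decan-7-yl]but-3-en-2-ol | CC(=C)C(O)C[C@@]1(C)[C@@H](C)CCC2(OCCO2)[C@@H]1C
F12 | step 13 | ethyl 4-chloro-3-methylbut-2-enoate | CCOC(=O)C=C(C)CCl
F13 | step 13 | [(4-chloro-1-ethoxy-3-methylbuta-1,3-dien-1-yl)oxy]trimethylsilane | CCOC(O[Si](C)(C)C)=CC(C)=CCl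
F14 | step 13 | ethyl 4-chloro-3-methyl-5,7-dioxo-6-SC-hepta-2,6-dienoate | CCOC(=O)C=C(C)C(Cl)C(=O)C(=C=O)C/C=C(\C)[C@@H](O[Si](C)(C)C(C)(C)C)C[C@@]1(C)[C@@H](C)CCC2(OCCO2)[C@@H]1C
F15 | step 13 | ethyl 3-chloro-4-hydroxy-2-methyl-6-oxo-5-SC-cyclohexa-2,4-diene-1-carboxylate | CCOC(=O)C1C(C)=C(Cl)C(O)=C(C/C=C(\C)[C@@H](O[Si](C)(C)C(C)(C)C)C[C@@]2(C)[C@@H](C)CCC3(OCCO3)[C@@H]2C)C1=O
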